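## Retrosynthetic overview

1. Isolappaol A ⇐ one acyclic seco compound. Its γ-hydroxy tert-butyl ester gives the γ-lactone, and its 1-(4-hydroxyaryl)-2-arylpropane-1,3-diol with the ortho phenol gives the trans-2,3-dihydrobenzofuran. Both rings close together in the last operation, which also sets C-2 of the benzofuran.
2. Seco compound ⇐ LiBH4 reduction of a bis(N-acyloxazolidinone); an Evans syn-aldol with vanillin acetate sets benzofuran C-3.
3. Arylacetyl imide ⇐ Pd-catalysed α-arylation of an N-acetyloxazolidinone silyl enolate with the aryl bromide of a syn-2,3-dibenzylsuccinate.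
4. syn-Dibenzylsuccinate ⇐ Evans alkylation (lactone C-4) of the imide of an (R)-2-benzylsuccinic half-ester ⇐ Rh–DuPhos hydrogenation (lactone C-3) of the Stobbe half-ester from MOM-protected 5-bromovanillin and di-tert-butyl succinate.
5. Ring order: no non-aromatic ring exists before the final step; lactone and dihydrofuran then form in one pot.

Assumption: the six numbered starting materials (1, 3, 6, 8, 13, 16), the catalysts and the common reagents are bought; the sense of induction quoted for each catalyst or auxiliary follows its established model.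

## Route

Step 1
Reactants: 1 5-bromovanillin (3-bromo-4-hydroxy-5-methoxybenzaldehyde)
Product: 2 3-bromo-5-methoxy-4-(methoxymethoxy)benzaldehyde
Conditions: MOMCl, i-Pr2NEt, CH2Cl2, 0 °C → rt
Reagents that add atoms: chloromethyl methyl ether, COCCl
Why: Williamson-type O-alkylation (MOM protection) of the phenol gives an acetal that survives the basic steps 2 and 7 and is cleaved by the acid of step 10.

Step 2
Reactants: 2 3-bromo-5-methoxy-4-(methoxymethoxy)benzaldehyde; 3 di-tert-butyl succinate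
Product: 4 (3E)-4-[3-bromo-5-methoxy-4-(methoxymethoxy)phenyl]-3-(tert-butoxycarbonyl)but-3-enoic acid
Conditions: t-BuOK, t-BuOH, 50 °C; then aq. HCl
Reagents that add atoms: none
Why: Stobbe condensation of a non-enolisable aldehyde with a succinic diester gives the (E)-alkylidene half-ester, in which the tert-butyl ester carbon (future lactone carbonyl) and the free acid (future CH2O) are differentiated; no stereocentre is formed.

Step 3
Reactants: 4 (3E)-4-[3-bromo-5-methoxy-4-(methoxymethoxy)phenyl]-3-(tert-butoxycarbonyl)but-3-enoic acid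
Product: 5 (3R)-3-{[3-bromo-5-methoxy-4-(methoxymethoxy)phenyl]methyl}-4-tert-butoxy-4-oxobutanoic acid
Conditions: H2 (5 bar), [((S,S)-Et-DuPhos)Rh(cod)]BF4 (0.5 mol%), NaOMe (0.1 equiv), MeOH, rt
Reagents that add atoms: none
Why: Burk-type Rh–DuPhos asymmetric hydrogenation of a Stobbe itaconate half-ester, in which carboxylate and olefin chelate rhodium and the (S,S)-ligand delivers H2 to one face, gives the (R)-2-benzylsuccinate (future lactone C-3; this substrate class typically gives ≥97% ee) and leaves the aryl bromide intact.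

Step 4
Reactants: 5 (3R)-3-{[3-bromo-5-methoxy-4-(methoxymethoxy)phenyl]methyl}-4-tert-butoxy-4-oxobutanoic acid; 6 (R)-4-benzyl-1,3-oxazolidin-2-one
Product: 7 tert-butyl (2R)-4-[(4R)-4-benzyl-2-oxo-1,3-oxazolidin-3-yl]-2-{[3-bromo-5-methoxy-4-(methoxymethoxy)phenyl]methyl}-4-oxobutanoate
Conditions: DCC, DMAP (cat.), CH2Cl2, 0 °C → rt
Reagents that add atoms: none
Why: Steglich-type (carbodiimide/DMAP) N-acylation of the oxazolidinone by the unhindered CH2CO2H; the stereocentre is β to the activated carbonyl and is not epimerised.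

Step 5
Reactants: 8 vanillyl alcohol (4-(hydroxymethyl)-2-methoxyphenol)
Product: 9 [3-methoxy-4-(methoxymethoxy)phenyl]methanol
Conditions: MOMCl, K2CO3, acetone, 0 °C → rt
Reagents that add atoms: chloromethyl methyl ether, COCCl
Why: Chemoselective Williamson alkylation of the phenoxide (pKa about 10) in the presence of the neutral benzylic alcohol.

Step 6
Reactants: 9 [3-methoxy-4-(methoxymethoxy)phenyl]methanol
Product: 10 4-(bromomethyl)-2-methoxy-1-(methoxymethoxy)benzene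
Conditions: CBr4, PPh3, CH2Cl2, 0 °C; used crude at once
Reagents that add atoms: carbon tetrabromide, BrC(Br)(Br)Br
Why: Appel reaction (bromide displaces the oxyphosphonium) runs under neutral conditions, so the acid-labile MOM ether survives.

Step 7
Reactants: 7 tert-butyl (2R)-4-[(4R)-4-benzyl-2-oxo-1,3-oxazolidin-3-yl]-2-{[3-bromo-5-methoxy-4-(methoxymethoxy)phenyl]methyl}-4-oxobutanoate; 10 4-(bromomethyl)-2-methoxy-1-(methoxymethoxy)benzene
Product: 12 tert-butyl (2R,3R)-3-{[(4R)-4-benzyl-2-oxo-1,3-oxazolidin-3-yl]carbonyl}-2-{[3-bromo-5-methoxy-4-(methoxymethoxy)phenyl]methyl}-4-[3-methoxy-4-(methoxymethoxy)phenyl]butanoate, via sodium Z-enolate 11 (not isolated)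
Conditions: NaHMDS, THF, −78 °C; then 10, −78 → −30 °C
Reagents that add atoms: sodium bis(trimethylsilyl)amide, C[Si](C)(C)[N-][Si](C)(C)C.[Na+] (its sodium is in 11 only; nothing from it remains in 12)
Why: Evans asymmetric alkylation, in which NaHMDS removes only the imide CH2 proton (far more acidic than the tertiary α-H of the tert-butyl ester) and the chelated Z-enolate is benzylated on the face opposite the benzyl group of the (R)-auxiliary, sets the new centre (future lactone C-4) as R and syn to the existing one under auxiliary control.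

Step 8
Reactants: 12 tert-butyl (2R,3R)-3-{[(4R)-4-benzyl-2-oxo-1,3-oxazolidin-3-yl]carbonyl}-2-{[3-bromo-5-methoxy-4-(methoxymethoxy)phenyl]methyl}-4-[3-methoxy-4-(methoxymethoxy)phenyl]butanoate; 13 (S)-3-acetyl-4-benzyl-1,3-oxazolidin-2-one
Product: 15 tert-butyl (2R,3R)-3-{[(4R)-4-benzyl-2-oxo-1,3-oxazolidin-3-yl]carbonyl}-2-{[3-{2-[(4S)-4-benzyl-2-oxo-1,3-oxazolidin-3-yl]-2-oxoethyl}-5-methoxy-4-(methoxymethoxy)phenyl]methyl}-4-[3-methoxy-4-(methoxymethoxy)phenyl]butanoate, via TMS enol ether 14 (not isolated)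
Conditions: 13, TMSOTf, Et3N, CH2Cl2, 0 °C, evaporate; then 12, Pd(dba)2 (5 mol%), P(t-Bu)3 (10 mol%), ZnF2 (0.6 equiv), DMF, 80 °C
Reagents that add atoms: trimethylsilyl triflate, C[Si](C)(C)OS(=O)(=O)C(F)(F)F (its silyl group is in 14 only; nothing from it remains in 15)
Why: Hartwig-type Pd/P(t-Bu)3-catalysed α-arylation of a silyl enolate of an N-acyloxazolidinone with ZnF2 as mild activator needs no strong base, so the epimerisable imide α-centre, the tert-butyl ester and the MOM ethers survive; no stereocentre is formed.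

Step 9
Reactants: 15 tert-butyl (2R,3R)-3-{[(4R)-4-benzyl-2-oxo-1,3-oxazolidin-3-yl]carbonyl}-2-{[3-{2-[(4S)-4-benzyl-2-oxo-1,3-oxazolidin-3-yl]-2-oxoethyl}-5-methoxy-4-(methoxymethoxy)phenyl]methyl}-4-[3-methoxy-4-(methoxymethoxy)phenyl]butanoate; 16 vanillin acetate (4-formyl-2-methoxyphenyl acetate)
Product: 18 tert-butyl (2R,3R)-2-{[3-{(2S,3S)-3-[4-(acetyloxy)-3-methoxyphenyl]-1-[(4S)-4-benzyl-2-oxo-1,3-oxazolidin-3-yl]-3-hydroxy-1-oxopropan-2-yl}-5-methoxy-4-(methoxymethoxy)phenyl]methyl}-3-{[(4R)-4-benzyl-2-oxo-1,3-oxazolidin-3-yl]carbonyl}-4-[3-methoxy-4-(methoxymethoxy)phenyl]butanoate, via dibutylboron Z-enolate 17 (not isolated)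
Conditions: n-Bu2BOTf, i-Pr2NEt, CH2Cl2, −78 → 0 °C; 16, −78 → 0 °C; then pH 7 buffer, MeOH, H2O2, 0 °C
Reagents that add atoms: dibutylboron triflate, CCCCB(CCCC)OS(=O)(=O)C(F)(F)F (its boron is in 17 only; nothing from it remains in 18)
Why: Evans boron syn-aldol, in which soft enolisation touches only the much more acidic arylacetyl imide and the (Z)-boron enolate reacts through a Zimmerman–Traxler chair opposite the benzyl group of the (S)-auxiliary, fixes the α-carbon (future benzofuran C-3; S here, R after reduction) together with a syn (S) carbinol.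

Step 10
Reactants: 18 tert-butyl (2R,3R)-2-{[3-{(2S,3S)-3-[4-(acetyloxy)-3-methoxyphenyl]-1-[(4S)-4-benzyl-2-oxo-1,3-oxazolidin-3-yl]-3-hydroxy-1-oxopropan-2-yl}-5-methoxy-4-(methoxymethoxy)phenyl]methyl}-3-{[(4R)-4-benzyl-2-oxo-1,3-oxazolidin-3-yl]carbonyl}-4-[3-methoxy-4-(methoxymethoxy)phenyl]butanoate
Product: 20 isolappaol A, via seco triol ester 19 (not isolated)
Conditions: LiBH4, MeOH (1 equiv per LiBH4), THF, 0 °C → rt; then 3 M aq. HCl, THF, 45 °C
Reagents that add atoms: none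
Why: LiBH4 cleaves both N-acyloxazolidinones reductively (and the aryl acetate) but not the tert-butyl ester, and the acid then removes the MOM groups, lactonises the γ-hydroxy ester (both lactone centres already set and untouched) and ionises the p-hydroxybenzylic alcohol to a quinone-methide-type cation that the ortho phenol traps 5-exo under thermodynamic control (acid-induced phenylcoumaran closure), which places the aryl group trans to the fixed C-3 substituent and so sets C-2 as S.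

## Compound list

1 | 5-bromovanillin (3-bromo-4-hydroxy-5-methoxybenzaldehyde) | COc1cc(C=O)cc(Br)c1O | starting material
2 | 3-bromo-5-methoxy-4-(methoxymethoxy)benzaldehyde | COCOc1c(Br)cc(C=O)cc1OC | intermediate
3 | di-tert-butyl succinate | CC(C)(C)OC(=O)CCC(=O)OC(C)(C)C | starting material
4 | (3E)-4-[3-bromo-5-methoxy-4-(methoxymethoxy)phenyl]-3-(tert-butoxycarbonyl)but-3-enoic acid | OC(=O)C/C(C(=O)OC(C)(C)C)=C\c1cc(Br)c(OCOC)c(OC)c1 | intermediate
5 | (3R)-3-{[3-bromo-5-methoxy-4-(methoxymethoxy)phenyl]methyl}-4-tert-butoxy-4-oxobutanoic acid | OC(=O)C[C@@H](Cc1cc(Br)c(OCOC)c(OC)c1)C(=O)OC(C)(C)C | intermediate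
6 | (R)-4-benzyl-1,3-oxazolidin-2-one | O=C1N[C@H](Cc2ccccc2)CO1 | starting material
7 | tert-butyl (2R)-4-[(4R)-4-benzyl-2-oxo-1,3-oxazolidin-3-yl]-2-{[3-bromo-5-methoxy-4-(methoxymethoxy)phenyl]methyl}-4-oxobutanoate | O=C1OC[C@@H](Cc2ccccc2)N1C(=O)C[C@@H](Cc1cc(Br)c(OCOC)c(OC)c1)C(=O)OC(C)(C)C | intermediate
8 | vanillyl alcohol (4-(hydroxymethyl)-2-methoxyphenol) | COc1cc(CO)ccc1O | starting material
9 | [3-methoxy-4-(methoxymethoxy)phenyl]methanol | COCOc1ccc(CO)cc1OC | intermediate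
10 | 4-(bromomethyl)-2-methoxy-1-(methoxymethoxy)benzene | COCOc1ccc(CBr)cc1OC | intermediate
11 | sodium (Z)-enolate of imide 7 (formed in situ; ester-bearing stereocentre unchanged) | [Na+].[O-]/C(=C\[C@@H](Cc1cc(Br)c(OCOC)c(OC)c1)C(=O)OC(C)(C)C)N1[C@H](Cc2ccccc2)COC1=O | intermediate
12 | tert-butyl (2R,3R)-3-{[(4R)-4-benzyl-2-oxo-1,3-oxazolidin-3-yl]carbonyl}-2-{[3-bromo-5-methoxy-4-(methoxymethoxy)phenyl]methyl}-4-[3-methoxy-4-(methoxymethoxy)phenyl]butanoate | O=C1OC[C@@H](Cc2ccccc2)N1C(=O)[C@H](Cc1ccc(OCOC)c(OC)c1)[C@@H](Cc1cc(Br)c(OCOC)c(OC)c1)C(=O)OC(C)(C)C | intermediate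
13 | (S)-3-acetyl-4-benzyl-1,3-oxazolidin-2-one | CC(=O)N1[C@@H](Cc2ccccc2)COC1=O | starting material
14 | (4S)-4-benzyl-3-{1-[(trimethylsilyl)oxy]ethenyl}-1,3-oxazolidin-2-one (formed in situ) | C=C(O[Si](C)(C)C)N1[C@@H](Cc2ccccc2)COC1=O | intermediate
15 | tert-butyl (2R,3R)-3-{[(4R)-4-benzyl-2-oxo-1,3-oxazolidin-3-yl]carbonyl}-2-{[3-{2-[(4S)-4-benzyl-2-oxo-1,3-oxazolidin-3-yl]-2-oxoethyl}-5-methoxy-4-(methoxymethoxy)phenyl]methyl}-4-[3-methoxy-4-(methoxymethoxy)phenyl]butanoate | O=C1OC[C@@H](Cc2ccccc2)N1C(=O)[C@H](Cc1ccc(OCOC)c(OC)c1)[C@@H](Cc1cc(CC(=O)N2[C@@H](Cc3ccccc3)COC2=O)c(OCOC)c(OC)c1)C(=O)OC(C)(C)C | intermediate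
16 | vanillin acetate (4-formyl-2-methoxyphenyl acetate) | CC(=O)Oc1ccc(C=O)cc1OC | starting material
17 | dibutylboron (Z)-enolate of the arylacetyl imide of 15 (formed in situ) | O=C1OC[C@@H](Cc2ccccc2)N1C(=O)[C@H](Cc1ccc(OCOC)c(OC)c1)[C@@H](Cc1cc(/C=C(\OB(CCCC)CCCC)N2[C@@H](Cc3ccccc3)COC2=O)c(OCOC)c(OC)c1)C(=O)OC(C)(C)C | intermediate
18 | tert-butyl (2R,3R)-2-{[3-{(2S,3S)-3-[4-(acetyloxy)-3-methoxyphenyl]-1-[(4S)-4-benzyl-2-oxo-1,3-oxazolidin-3-yl]-3-hydroxy-1-oxopropan-2-yl}-5-methoxy-4-(methoxymethoxy)phenyl]methyl}-3-{[(4R)-4-benzyl-2-oxo-1,3-oxazolidin-3-yl]carbonyl}-4-[3-methoxy-4-(methoxymethoxy)phenyl]butanoate (syn-aldol adduct) | O=C1OC[C@@H](Cc2ccccc2)N1C(=O)[C@H](Cc1ccc(OCOC)c(OC)c1)[C@@H](Cc1cc([C@H](C(=O)N2[C@@H](Cc3ccccc3)COC2=O)[C@H](O)c2ccc(OC(C)=O)c(OC)c2)c(OCOC)c(OC)c1)C(=O)OC(C)(C)C | intermediate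
19 | tert-butyl (2R,3R)-2-{[3-[(1S,2R)-1,3-dihydroxy-1-(4-hydroxy-3-methoxyphenyl)propan-2-yl]-5-methoxy-4-(methoxymethoxy)phenyl]methyl}-3-(hydroxymethyl)-4-[3-methoxy-4-(methoxymethoxy)phenyl]butanoate (seco compound, formed in situ) | OC[C@H](Cc1ccc(OCOC)c(OC)c1)[C@@H](Cc1cc([C@H](CO)[C@H](O)c2ccc(O)c(OC)c2)c(OCOC)c(OC)c1)C(=O)OC(C)(C)C | intermediate
20 | isolappaol A, (3R,4R)-3-{[(2S,3R)-2-(4-hydroxy-3-methoxyphenyl)-3-(hydroxymethyl)-7-methoxy-2,3-dihydro-1-benzofuran-5-yl]methyl}-4-[(4-hydroxy-3-methoxyphenyl)methyl]oxolan-2-one | COc1cc(C[C@H]2COC(=O)[C@@H]2Cc2cc(OC)c3c(c2)[C@H](CO)[C@@H](c2ccc(O)c(OC)c2)O3)ccc1O | target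

## Step count and risk

Total step count: 10. Longest linear sequence: 8 steps (1, 2, 3, 4, 7, 8, 9, 10) from 5-bromovanillin; steps 5 and 6 make the side-arm bromide.

The three steps most likely to fail are 10, 8 and 9.

Step 10 (double reductive cleavage, then double ring closure). The lithium alkoxide may attack the tert-butyl ester early, and the resulting lactone would be over-reduced. The hindered imide may also open at the ring carbonyl, and the free 1,3-diol may fragment under acid. The fallback sets out from 18 and removes the hydride from the picture. Both auxiliaries and the aryl acetate are cleaved hydrolytically (LiOH, H2O2, THF–H2O, 0 °C, exocyclic cleavage even at the hindered imide) to give the diacid tert-butyl ester F1. BH3·THF then reduces only the two free carboxylic acids, since the tert-butyl ester is inert and no lactone can form during the reduction. This gives 19 as an isolated compound, where the fallback comes back to the route; the acid-induced ring closures are then run on pure 19 as a separate operation to 20.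

Step 8 (α-arylation with an imide silyl enolate at a hindered, electron-rich aryl bromide). The fallback sets out from 12 and builds the arm at the ester level, loading the auxiliary afterwards. Pd-catalysed coupling of 12 with the Reformatsky reagent of benzyl bromoacetate (Pd(dba)2, Q-Phos, THF, rt) gives the benzyl arylacetate F2. Hydrogenolysis (H2, Pd/C, EtOAc) gives the arylacetic acid F3. DCC/DMAP coupling of F3 with (S)-4-benzyl-1,3-oxazolidin-2-one gives 15, where the fallback comes back to the route.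

Step 9 (boron aldol next to a tert-butyl ester, MOM ethers and a second imide; the adduct is prone to retro-aldol). The fallback sets out from 12 and brings the carbinol carbon in as an acyl group, so the α-centre is set by auxiliary-controlled C-acylation. This has the opposite facial sense to the aldol and therefore needs the antipodal auxiliary.
- Arylation of 12 as in step 8, but with the (R)-configured silyl enol ether F4 (from (R)-3-acetyl-4-benzyl-1,3-oxazolidin-2-one, TMSOTf, Et3N), gives the arylacetyl imide F5.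
- LDA (THF, −78 °C) then 4-acetoxy-3-methoxybenzoyl chloride gives the β-keto imide F6. The acid chloride adds anti to the benzyl group of the chelated Z-enolate, and allylic strain holds the product against enolisation.
- Zn(BH4)2 (chelation control) gives the syn-β-hydroxy imide F7.
- LiBH4 as in step 10 then gives 19, where the fallback comes back to the route. The carbinol configuration is in any case re-set in the cyclisation.

## Further compounds

F1 | step 10 | (2R,3R)-3-{[3-[(1S,2S)-1-carboxy-2-hydroxy-2-(4-hydroxy-3-methoxyphenyl)ethyl]-5-methoxy-4-(methoxymethoxy)phenyl]methyl}-4-tert-butoxy-2-{[3-methoxy-4-(methoxymethoxy)phenyl]methyl}-4-oxobutanoic acid | OC(=O)[C@H](Cc1ccc(OCOC)c(OC)c1)[C@@H](Cc1cc([C@H](C(O)=O)[C@H](O)c2ccc(O)c(OC)c2)c(OCOC)c(OC)c1)C(=O)OC(C)(C)C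
F2 | step 8 | tert-butyl (2R,3R)-3-{[(4R)-4-benzyl-2-oxo-1,3-oxazolidin-3-yl]carbonyl}-2-{[3-[2-(benzyloxy)-2-oxoethyl]-5-methoxy-4-(methoxymethoxy)phenyl]methyl}-4-[3-methoxy-4-(methoxymethoxy)phenyl]butanoate | O=C1OC[C@@H](Cc2ccccc2)N1C(=O)[C@H](Cc1ccc(OCOC)c(OC)c1)[C@@H](Cc1cc(CC(=O)OCc2ccccc2)c(OCOC)c(OC)c1)C(=O)OC(C)(C)C
F3 | step 8 | 2-{5-[(2R,3R)-3-{[(4R)-4-benzyl-2-oxo-1,3-oxazolidin-3-yl]carbonyl}-2-(tert-butoxycarbonyl)-4-[3-methoxy-4-(methoxymethoxy)phenyl]butyl]-3-methoxy-2-(methoxymethoxy)phenyl}acetic acid | O=C1OC[C@@H](Cc2ccccc2)N1C(=O)[C@H](Cc1ccc(OCOC)c(OC)c1)[C@@H](Cc1cc(CC(O)=O)c(OCOC)c(OC)c1)C(=O)OC(C)(C)C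
F4 | step 9 | (4R)-4-benzyl-3-{1-[(trimethylsilyl)oxy]ethenyl}-1,3-oxazolidin-2-one | C=C(O[Si](C)(C)C)N1[C@H](Cc2ccccc2)COC1=O
F5 | step 9 | tert-butyl (2R,3R)-3-{[(4R)-4-benzyl-2-oxo-1,3-oxazolidin-3-yl]carbonyl}-2-{[3-{2-[(4R)-4-benzyl-2-oxo-1,3-oxazolidin-3-yl]-2-oxoethyl}-5-methoxy-4-(methoxymethoxy)phenyl]methyl}-4-[3-methoxy-4-(methoxymethoxy)phenyl]butanoate | O=C1OC[C@@H](Cc2ccccc2)N1C(=O)[C@H](Cc1ccc(OCOC)c(OC)c1)[C@@H](Cc1cc(CC(=O)N2[C@H](Cc3ccccc3)COC2=O)c(OCOC)c(OC)c1)C(=O)OC(C)(C)C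
F6 | step 9 | tert-butyl (2R,3R)-2-{[3-{(2S)-3-[4-(acetyloxy)-3-methoxyphenyl]-1-[(4R)-4-benzyl-2-oxo-1,3-oxazolidin-3-yl]-1,3-dioxopropan-2-yl}-5-methoxy-4-(methoxymethoxy)phenyl]methyl}-3-{[(4R)-4-benzyl-2-oxo-1,3-oxazolidin-3-yl]carbonyl}-4-[3-methoxy-4-(methoxymethoxy)phenyl]butanoate | O=C1OC[C@@H](Cc2ccccc2)N1C(=O)[C@H](Cc1ccc(OCOC)c(OC)c1)[C@@H](Cc1cc([C@H](C(=O)N2[C@H](Cc3ccccc3)COC2=O)C(=O)c2ccc(OC(C)=O)c(OC)c2)c(OCOC)c(OC)c1)C(=O)OC(C)(C)C
F7 | step 9 | tert-butyl (2R,3R)-2-{[3-{(2S,3S)-3-[4-(acetyloxy)-3-methoxyphenyl]-1-[(4R)-4-benzyl-2-oxo-1,3-oxazolidin-3-yl]-3-hydroxy-1-oxopropan-2-yl}-5-methoxy-4-(methoxymethoxy)phenyl]methyl}-3-{[(4R)-4-benzyl-2-oxo-1,3-oxazolidin-3-yl]carbonyl}-4-[3-methoxy-4-(methoxymethoxy)phenyl]butanoate | O=C1OC[C@@H](Cc2ccccc2)N1C(=O)[C@H](Cc1ccc(OCOC)c(OC)c1)[C@@H](Cc1cc([C@H](C(=O)N2[C@H](Cc3ccccc3)COC2=O)[C@H](O)c2ccc(OC(C)=O)c(OC)c2)c(OCOC)c(OC)c1)C(=O)OC(C)(C)C
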